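**Retrosynthetic overview**

1. The enyne is made last from an (E)-enal (Colvin alkynylation), itself from an (E)-enoate. The C12 bromide comes from SN2 inversion of a C12 alcohol that stays a benzyl ether until after the key step.
2. The oxane ring (O–C6–C7–C8–C9–C10) is made by ring expansion of the isomeric bridged oxolane (O–C6–C7–C8–C9, bromine on exocyclic C10): an acid-mediated 1,2-interchange of oxygen and bromine across C9–C10 through one bromonium ion.
3. Enabling feature: in the target the oxane oxygen on C10 and the bromine on C9 form a trans (antiperiplanar) β-bromo ether, and the same oxygen also sits on C6. The oxane and the 6,9-oxolane with bromine on C10 are therefore the 6-endo and 5-exo closures of the C6 oxygen onto one bromine-bridged C9/C10 unit.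
4. The oxolane comes from transannular 5-exo bromoetherification of a (Z)-9,10-oxocene by the C6 hydroxyl; C6 is set by a chelation-controlled vinylogous Mukaiyama aldol on the oxocene aldehyde.
5. The oxocene comes from two Evans glycolate alkylations, a chelation-controlled ethyl addition and ring-closing metathesis. Ring order: oxocene (eight) → bridged oxolane (five) → oxane (six, by expansion).

Key step: step 15

Remark: locants C1–C15 in the text are those of the carbon chain of the target (C1 = alkyne CH, C15 = CH3 of the ethyl group); O6 is the oxygen that ends on C6 and C10.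

**Route**

Step 1
Reactants: 1 (4S)-4-benzyl-1,3-oxazolidin-2-one; 2 (benzyloxy)acetyl chloride
Product: 3 (4S)-4-benzyl-3-[(benzyloxy)acetyl]-1,3-oxazolidin-2-one
Conditions: n-BuLi, THF, −78 °C; then 2, −78 → 0 °C
Reagents that add atoms: (benzyloxy)acetyl chloride (2), O=C(Cl)COCc1ccccc1
Why: N-acylation of the lithiated Evans oxazolidinone by an acid chloride; no new stereocentre.

Step 2
Reactants: 3; 4 allyl iodide
Product: 5 (4S)-4-benzyl-3-[(2R)-2-(benzyloxy)pent-4-enoyl]-1,3-oxazolidin-2-one
Conditions: NaN(SiMe3)2, THF, −78 °C; 4, −78 → −45 °C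
Reagents that add atoms: allyl iodide (4), C=CCI
Why: Evans-type asymmetric alkylation of the chelated sodium (Z)-glycolate enolate; the benzyl group of the auxiliary shields one face and allyl iodide enters from the other, which sets C12 as (R).

Step 3
Reactants: 5
Product: 6 (2R)-2-(benzyloxy)pent-4-en-1-ol
Conditions: LiBH4, MeOH (1 equiv), Et2O, 0 °C
Reagents that add atoms: none
Why: Reductive cleavage of the N-acyl oxazolidinone by LiBH4 should give the primary alcohol without touching C12 and return the auxiliary.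

Step 4
Reactants: 6
Product: 7 (2R)-2-(benzyloxy)pent-4-enal
Conditions: Dess–Martin periodinane, NaHCO3, CH2Cl2, 0 °C → rt
Reagents that add atoms: none
Why: Dess–Martin oxidation of a primary alcohol under non-basic conditions that should not epimerize the α-alkoxy centre.

Step 5
Reactants: 7; 8 ethylmagnesium bromide
Product: 9 (3R,4R)-4-(benzyloxy)hept-6-en-3-ol
Conditions: MgBr2·OEt2, CH2Cl2, −78 °C; EtMgBr (Et2O), −78 °C
Reagents that add atoms: ethylmagnesium bromide (8), CC[Mg]Br
Why: Cram-chelate-controlled Grignard addition; magnesium bridges the aldehyde and benzyloxy oxygens and ethyl adds from the face of the α-hydrogen, which should give the syn alcohol and set C13 as (R).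

Step 6
Reactants: 9; 10 bromoacetic acid
Product: 11 {[(3R,4R)-4-(benzyloxy)hept-6-en-3-yl]oxy}acetic acid
Conditions: NaH (3 equiv), THF/DMF, 0 °C → rt; aq. HCl work-up
Reagents that add atoms: bromoacetic acid (10), OC(=O)CBr
Why: Williamson etherification of the sodium alkoxide with sodium bromoacetate; no stereocentre is touched.

Step 7
Reactants: 11; 12 pivaloyl chloride; 1 (4S)-4-benzyl-1,3-oxazolidin-2-one
Product: 14 (4S)-4-benzyl-3-({[(3R,4R)-4-(benzyloxy)hept-6-en-3-yl]oxy}acetyl)-1,3-oxazolidin-2-one, via mixed pivalic anhydride 13 (not isolated)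
Conditions: 12, Et3N, THF, −78 → 0 °C; then 1/n-BuLi (THF, −78 °C), −78 → 0 °C
Reagents that add atoms: (4S)-4-benzyl-1,3-oxazolidin-2-one (1), O=C1N[C@@H](Cc2ccccc2)CO1
Why: Acylation of the lithiated oxazolidinone by the mixed anhydride at its less hindered glycolyl carbonyl; no new stereocentre.

Step 8
Reactants: 14; 4 allyl iodide
Product: 15 (4S)-4-benzyl-3-[(2R)-2-{[(3R,4R)-4-(benzyloxy)hept-6-en-3-yl]oxy}pent-4-enoyl]-1,3-oxazolidin-2-one
Conditions: NaN(SiMe3)2, THF, −78 °C; 4, −78 → −45 °C
Reagents that add atoms: allyl iodide (4), C=CCI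
Why: Second Evans-type glycolate alkylation; the auxiliary again directs allyl iodide to one enolate face and sets C7 as (R), independent of the remote ether substituent.

Step 9
Reactants: 15
Product: 16 (4S)-4-benzyl-3-{[(2R,4Z,7R,8R)-7-(benzyloxy)-8-ethyl-3,6,7,8-tetrahydro-2H-oxocin-2-yl]carbonyl}-1,3-oxazolidin-2-one
Conditions: RuCl2(PCy3)2(=CHPh) (first-generation Grubbs catalyst, 5 mol %), CH2Cl2 (5 mM), 40 °C
Reagents that add atoms: none
Why: Ring-closing metathesis; the gauche preference of the two C–O bonds of the α,α'-disubstituted ether should pre-organize the diene, and the eight-membered ring can hold only the (Z)-alkene.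

Step 10
Reactants: 16
Product: 17 [(2R,4Z,7R,8R)-7-(benzyloxy)-8-ethyl-3,6,7,8-tetrahydro-2H-oxocin-2-yl]methanol
Conditions: LiBH4, MeOH (1 equiv), Et2O, 0 °C
Reagents that add atoms: none
Why: Reductive cleavage of the N-acyl oxazolidinone by LiBH4; the ring alkene and the stereocentres are not affected.

Step 11
Reactants: 17
Product: 18 (2R,4Z,7R,8R)-7-(benzyloxy)-8-ethyl-3,6,7,8-tetrahydro-2H-oxocine-2-carbaldehyde
Conditions: Dess–Martin periodinane, NaHCO3, CH2Cl2, 0 °C → rt
Reagents that add atoms: none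
Why: Dess–Martin oxidation to the α-alkoxy aldehyde under conditions that should leave C7 intact; the aldehyde is used at once.

Step 12
Reactants: 19 methyl (2E)-but-2-enoate; 20 tert-butyl(chloro)dimethylsilane
Product: 21 tert-butyl{[(1Z)-1-methoxybuta-1,3-dien-1-yl]oxy}dimethylsilane
Conditions: LiN(iPr)2, DMPU, THF, −78 °C; 20, −78 °C → rt
Reagents that add atoms: tert-butyl(chloro)dimethylsilane (20), CC(C)(C)[Si](C)(C)Cl
Why: γ-Deprotonation of the crotonate and O-silylation of the dienolate give the vinylogous silyl ketene acetal; the geometry of the ketene acetal is of no consequence for step 13.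

Step 13
Reactants: 18; 21
Product: 22 methyl (2E,5R)-5-[(2R,4Z,7R,8R)-7-(benzyloxy)-8-ethyl-3,6,7,8-tetrahydro-2H-oxocin-2-yl]-5-hydroxypent-2-enoate
Conditions: MgBr2·OEt2 (3 equiv), CH2Cl2, −78 → −30 °C; aq. NH4Cl
Reagents that add atoms: silyl dienolate (21), C=C/C=C(/OC)O[Si](C)(C)C(C)(C)C
Why: Chelation-controlled vinylogous Mukaiyama aldol; MgBr2 bridges the aldehyde oxygen and the ring oxygen on C7 and the dienolate attacks through its γ-carbon from the face of H-7, which should give the 6,7-syn alcohol (C6 R) and the (E)-enoate.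

Step 14
Reactants: 22; 23 N-bromosuccinimide
Product: 24 methyl (2E)-4-[(1R,3R,4R,6R,7R,9R)-4-(benzyloxy)-6-bromo-3-ethyl-2,8-dioxabicyclo[5.2.1]decan-9-yl]but-2-enoate
Conditions: NBS, NaHCO3, CH2Cl2, 0 °C, dark
Reagents that add atoms: N-bromosuccinimide (23), O=C1CCC(=O)N1Br
Why: Transannular bromoetherification in the kinetic 5-exo mode: NBS delivers bromine to the alkene face remote from the tethered C6 hydroxyl while that hydroxyl bonds to C9 from the opposite side in one nucleophile-assisted anti addition (no free ion is expected in this buffered, weakly ionizing medium), which sets C9 (R) and C10 (R), and only the cis-bridged oxolane is geometrically possible (any 6-endo isomer formed here is already 26 and is carried on).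

Step 15
Reactants: 24
Product: 26 methyl (2E)-4-[(1R,3R,4R,6S,8R,10S)-4-(benzyloxy)-10-bromo-3-ethyl-2,7-dioxabicyclo[4.2.2]decan-8-yl]but-2-enoate, via bromonium ion 25 (not isolated)
Conditions: CF3SO3H (10 mol %), 4 Å molecular sieves, CH2Cl2, −20 → 0 °C; Et3N quench
Reagents that add atoms: none
Why: Protonation of the oxolane oxygen (O6, bridging C6 and C9) turns it into a leaving group that the antiperiplanar C10 bromine expels from C9, which gives bromonium ion 25 as a discrete intermediate with the C6 hydroxyl still tethered; re-closure of that hydroxyl on C10 and loss of the proton give the oxane, so that oxygen moves from C9 to C10, bromine from C10 to C9, and the five-membered ring becomes six-membered. The closest known reaction type is the acid-promoted equilibration of kinetic 5-exo halo- and seleno-ethers into their 6-endo isomers through the onium ion, including the isomerization of 2-(1-bromoalkyl)oxolanes to 3-bromooxanes and of dibromo-9-oxabicyclo[4.2.1]nonane to the 9-oxabicyclo[3.3.1]nonane isomer. The oxane is closed in the 6-endo mode by backside opening of the bromonium ion at C10. C9 and C10 are both inverted stereospecifically (Br and O stay anti), so their configuration (9S,10S) is dictated by the alkene face on which bromine was placed in step 14. The step needs the equilibrium to lie on the oxane side and the C9/C10 pair to be the only unit that ionizes: the first is expected from the exchange of the 2,4-bridged oxolane and its nine-membered ring for an oxane and an eight-membered ring; the second is secured by keeping C12 as its benzyl ether (no second β-bromo ether) and by using a Brønsted acid without a halophilic metal, which should not ionize the C–Br bond towards transannular oxonium ions.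

Step 16
Reactants: 26
Product: 27 methyl (2E)-4-[(1R,3R,4R,6S,8R,10S)-10-bromo-3-ethyl-4-hydroxy-2,7-dioxabicyclo[4.2.2]decan-8-yl]but-2-enoate
Conditions: DDQ, CH2Cl2/pH 7 buffer, 525 nm LED, rt
Reagents that add atoms: none
Why: Oxidative debenzylation by photoexcited DDQ (benzylic hydride abstraction, hydrolysis of the oxocarbenium ion); the electron-poor enoate and the alkyl bromide should be inert and no stereocentre changes.

Step 17
Reactants: 27; 28 tetrabromomethane
Product: 29 methyl (2E)-4-[(1R,3R,4S,6S,8R,10S)-4,10-dibromo-3-ethyl-2,7-dioxabicyclo[4.2.2]decan-8-yl]but-2-enoate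
Conditions: CBr4, P(n-C8H17)3, toluene, 70 °C
Reagents that add atoms: tetrabromomethane (28), BrC(Br)(Br)Br
Why: Appel-type bromination; SN2 displacement of the oxyphosphonium group by bromide inverts C12 to (S), trans to the ethyl group.

Step 18
Reactants: 29
Product: 30 (2E)-4-[(1R,3R,4S,6S,8R,10S)-4,10-dibromo-3-ethyl-2,7-dioxabicyclo[4.2.2]decan-8-yl]but-2-en-1-ol
Conditions: iBu2AlH, CH2Cl2, −78 °C
Reagents that add atoms: none
Why: 1,2-Reduction of the enoate to the allylic alcohol by iBu2AlH at low temperature; the secondary bromides and the alkene geometry should be untouched.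

Step 19
Reactants: 30
Product: 31 (2E)-4-[(1R,3R,4S,6S,8R,10S)-4,10-dibromo-3-ethyl-2,7-dioxabicyclo[4.2.2]decan-8-yl]but-2-enal
Conditions: MnO2, CH2Cl2, rt
Reagents that add atoms: none
Why: Selective, neutral MnO2 oxidation of the allylic alcohol to the (E)-enal.

Step 20
Reactants: 31; 32 (trimethylsilyl)diazomethane
Product: 33 (1R,3R,4S,6S,8R,10S)-4,10-dibromo-3-ethyl-8-[(2E)-pent-2-en-4-yn-1-yl]-2,7-dioxabicyclo[4.2.2]decane
Conditions: 32, LiN(iPr)2, THF, −78 → 0 °C
Reagents that add atoms: (trimethylsilyl)diazomethane (32), C[Si](C)(C)C=[N+]=[N-]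
Why: Colvin homologation; addition of lithiated trimethylsilyldiazomethane to the aldehyde, Peterson-type elimination, loss of N2 and a 1,2-hydride shift give the terminal alkyne, and at −78 °C addition should outrun γ-deprotonation so that the (E)-alkene and the bromides are kept.

**Compound list**

1 | (4S)-4-benzyl-1,3-oxazolidin-2-one | O=C1N[C@@H](Cc2ccccc2)CO1 | starting material
2 | (benzyloxy)acetyl chloride | O=C(Cl)COCc1ccccc1 | starting material
3 | (4S)-4-benzyl-3-[(benzyloxy)acetyl]-1,3-oxazolidin-2-one | O=C(COCc1ccccc1)N1[C@@H](Cc2ccccc2)COC1=O | intermediate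
4 | allyl iodide | C=CCI | starting material
5 | (4S)-4-benzyl-3-[(2R)-2-(benzyloxy)pent-4-enoyl]-1,3-oxazolidin-2-one | O=C([C@@H](CC=C)OCc1ccccc1)N1[C@@H](Cc2ccccc2)COC1=O | intermediate
6 | (2R)-2-(benzyloxy)pent-4-en-1-ol | OC[C@@H](CC=C)OCc1ccccc1 | intermediate
7 | (2R)-2-(benzyloxy)pent-4-enal | O=C[C@@H](CC=C)OCc1ccccc1 | intermediate
8 | ethylmagnesium bromide | CC[Mg]Br | starting material
9 | (3R,4R)-4-(benzyloxy)hept-6-en-3-ol | CC[C@@H](O)[C@H](OCc1ccccc1)CC=C | intermediate
10 | bromoacetic acid | OC(=O)CBr | starting material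
11 | {[(3R,4R)-4-(benzyloxy)hept-6-en-3-yl]oxy}acetic acid | CC[C@@H](OCC(=O)O)[C@H](OCc1ccccc1)CC=C | intermediate
12 | pivaloyl chloride | CC(C)(C)C(=O)Cl | starting material
13 | {[(3R,4R)-4-(benzyloxy)hept-6-en-3-yl]oxy}acetic pivalic anhydride (not isolated) | CC[C@@H](OCC(=O)OC(=O)C(C)(C)C)[C@H](OCc1ccccc1)CC=C | intermediate
14 | (4S)-4-benzyl-3-({[(3R,4R)-4-(benzyloxy)hept-6-en-3-yl]oxy}acetyl)-1,3-oxazolidin-2-one | CC[C@@H](OCC(=O)N1[C@@H](Cc2ccccc2)COC1=O)[C@H](OCc1ccccc1)CC=C | intermediate
15 | (4S)-4-benzyl-3-[(2R)-2-{[(3R,4R)-4-(benzyloxy)hept-6-en-3-yl]oxy}pent-4-enoyl]-1,3-oxazolidin-2-one | CC[C@@H](O[C@H](CC=C)C(=O)N1[C@@H](Cc2ccccc2)COC1=O)[C@H](OCc1ccccc1)CC=C | intermediate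
16 | (4S)-4-benzyl-3-{[(2R,4Z,7R,8R)-7-(benzyloxy)-8-ethyl-3,6,7,8-tetrahydro-2H-oxocin-2-yl]carbonyl}-1,3-oxazolidin-2-one | CC[C@H]1O[C@@H](C(=O)N2[C@@H](Cc3ccccc3)COC2=O)C/C=C\C[C@H]1OCc1ccccc1 | intermediate
17 | [(2R,4Z,7R,8R)-7-(benzyloxy)-8-ethyl-3,6,7,8-tetrahydro-2H-oxocin-2-yl]methanol | CC[C@H]1O[C@@H](CO)C/C=C\C[C@H]1OCc1ccccc1 | intermediate
18 | (2R,4Z,7R,8R)-7-(benzyloxy)-8-ethyl-3,6,7,8-tetrahydro-2H-oxocine-2-carbaldehyde | CC[C@H]1O[C@@H](C=O)C/C=C\C[C@H]1OCc1ccccc1 | intermediate
19 | methyl (2E)-but-2-enoate | C/C=C/C(=O)OC | starting material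
20 | tert-butyl(chloro)dimethylsilane | CC(C)(C)[Si](C)(C)Cl | starting material
21 | tert-butyl{[(1Z)-1-methoxybuta-1,3-dien-1-yl]oxy}dimethylsilane | C=C/C=C(/OC)O[Si](C)(C)C(C)(C)C | intermediate
22 | methyl (2E,5R)-5-[(2R,4Z,7R,8R)-7-(benzyloxy)-8-ethyl-3,6,7,8-tetrahydro-2H-oxocin-2-yl]-5-hydroxypent-2-enoate | CC[C@H]1O[C@@H]([C@H](O)C/C=C/C(=O)OC)C/C=C\C[C@H]1OCc1ccccc1 | intermediate
23 | N-bromosuccinimide | O=C1CCC(=O)N1Br | starting material
24 | methyl (2E)-4-[(1R,3R,4R,6R,7R,9R)-4-(benzyloxy)-6-bromo-3-ethyl-2,8-dioxabicyclo[5.2.1]decan-9-yl]but-2-enoate | COC(=O)/C=C/C[C@H]1O[C@@H]2C[C@H]1O[C@H](CC)[C@H](OCc1ccccc1)C[C@H]2Br | intermediate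
25 | C9/C10 bromonium ion carrying the free C6 hydroxyl, bromine on the face remote from that hydroxyl (not isolated) | CC[C@H]1O[C@@H]([C@H](O)C/C=C/C(=O)OC)C[C@@H]2[Br+][C@@H]2C[C@H]1OCc1ccccc1 | intermediate
26 | methyl (2E)-4-[(1R,3R,4R,6S,8R,10S)-4-(benzyloxy)-10-bromo-3-ethyl-2,7-dioxabicyclo[4.2.2]decan-8-yl]but-2-enoate | COC(=O)/C=C/C[C@H]1O[C@H]2C[C@@H](OCc3ccccc3)[C@@H](CC)O[C@@H]1C[C@@H]2Br | intermediate
27 | methyl (2E)-4-[(1R,3R,4R,6S,8R,10S)-10-bromo-3-ethyl-4-hydroxy-2,7-dioxabicyclo[4.2.2]decan-8-yl]but-2-enoate | COC(=O)/C=C/C[C@H]1O[C@H]2C[C@@H](O)[C@@H](CC)O[C@@H]1C[C@@H]2Br | intermediate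
28 | tetrabromomethane | BrC(Br)(Br)Br | starting material
29 | methyl (2E)-4-[(1R,3R,4S,6S,8R,10S)-4,10-dibromo-3-ethyl-2,7-dioxabicyclo[4.2.2]decan-8-yl]but-2-enoate | COC(=O)/C=C/C[C@H]1O[C@H]2C[C@H](Br)[C@@H](CC)O[C@@H]1C[C@@H]2Br | intermediate
30 | (2E)-4-[(1R,3R,4S,6S,8R,10S)-4,10-dibromo-3-ethyl-2,7-dioxabicyclo[4.2.2]decan-8-yl]but-2-en-1-ol | OC/C=C/C[C@H]1O[C@H]2C[C@H](Br)[C@@H](CC)O[C@@H]1C[C@@H]2Br | intermediate
31 | (2E)-4-[(1R,3R,4S,6S,8R,10S)-4,10-dibromo-3-ethyl-2,7-dioxabicyclo[4.2.2]decan-8-yl]but-2-enal | O=C/C=C/C[C@H]1O[C@H]2C[C@H](Br)[C@@H](CC)O[C@@H]1C[C@@H]2Br | intermediate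
32 | (trimethylsilyl)diazomethane | C[Si](C)(C)C=[N+]=[N-] | starting material
33 | (1R,3R,4S,6S,8R,10S)-4,10-dibromo-3-ethyl-8-[(2E)-pent-2-en-4-yn-1-yl]-2,7-dioxabicyclo[4.2.2]decane (CNP0202038.1) | C#C/C=C/C[C@H]1O[C@H]2C[C@H](Br)[C@@H](CC)O[C@@H]1C[C@@H]2Br | target

**Count and risks**

Total step count: 20. Longest linear sequence: 19 steps (steps 1–11 and 13–20; step 12 is a one-step side branch).

Steps most likely to fail:

1. Step 15. The equilibration may stop on the oxolane side, or the bromonium ion may be drained by transannular capture through the oxocane oxygen or the benzyl ether oxygen. The fallback sets out from 22 and comes back at 26. Compound 22 is cyclized with 2,4,4,6-tetrabromocyclohexa-2,5-dienone in MeNO2 at −20 °C, a more ionizing medium in which the closures of the C6 hydroxyl on C9 and on C10 of bromonium ion 25 are partitioned kinetically. Compound 26 is separated by chromatography; the 5-exo isomer 24 is returned to 22 by reductive β-elimination (Zn dust, AcOH, EtOH, rt) and recycled. This fallback makes no new compound (F0).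

2. Step 17. The ring oxygen on C13 may participate at the oxyphosphonium stage (substitution with retention or ring contraction), or E2 elimination may compete. The fallback sets out from 27 and comes back at 29. The alcohol is converted with ClCH2SO2Cl and pyridine (CH2Cl2, 0 °C) into the isolated sulfonate methyl (2E)-4-[(1R,3R,4R,6S,8R,10S)-10-bromo-4-{[(chloromethyl)sulfonyl]oxy}-3-ethyl-2,7-dioxabicyclo[4.2.2]decan-8-yl]but-2-enoate F1. This is displaced in a separate operation by soluble bromide (Bu4NBr, toluene, 50 °C) with inversion, a non-ionizing medium with a high bromide concentration that favours direct SN2.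

3. Step 13. Chelation control may be lost (poor facial selectivity at C6), or the dienolate may attack through its α-carbon. The fallback sets out from 18 and comes back at 22. Chelation-controlled allylation (Bu3SnCH2CH=CH2, MgBr2·OEt2, CH2Cl2, −78 °C) gives the homoallylic alcohol (1R)-1-[(2R,4Z,7R,8R)-7-(benzyloxy)-8-ethyl-3,6,7,8-tetrahydro-2H-oxocin-2-yl]but-3-en-1-ol F2. Cross-metathesis of its terminal alkene with methyl acrylate (second-generation Grubbs catalyst RuCl2(H2IMes)(PCy3)(=CHPh), CH2Cl2, 40 °C) then gives the (E)-enoate 22.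

**Further compounds**

F0 | step 15 | none | none
F1 | step 17 | methyl (2E)-4-[(1R,3R,4R,6S,8R,10S)-10-bromo-4-{[(chloromethyl)sulfonyl]oxy}-3-ethyl-2,7-dioxabicyclo[4.2.2]decan-8-yl]but-2-enoate | COC(=O)/C=C/C[C@H]1O[C@H]2C[C@@H](OS(=O)(=O)CCl)[C@@H](CC)O[C@@H]1C[C@@H]2Br
F2 | step 13 | (1R)-1-[(2R,4Z,7R,8R)-7-(benzyloxy)-8-ethyl-3,6,7,8-tetrahydro-2H-oxocin-2-yl]but-3-en-1-ol | CC[C@H]1O[C@@H]([C@H](O)CC=C)C/C=C\C[C@H]1OCc1ccccc1
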